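**Retrosynthetic overview**

1. The target comes from alkannin by a late Steglich acylation of the side-chain hydroxyl (both phenols are peri-chelated). Alkannin comes from a 2-substituted 5,8-bis(methoxymethoxy)-1,4-naphthoquinone by acid removal of the acetals and the silyl ether.
2. The quinone comes from 5,8-bis(methoxymethoxy)-1-naphthols by para-oxidation, and the naphthols from a 2-substituted 1,4-epoxy-1,4-dihydronaphthalene by acid-catalysed bridge opening.
3. Key disconnection C1–C8a and C4–C4a. C1, C2, C3 and C4 of ring B, substituted only at C2, are the four carbons of a 3-substituted furan (its oxygen ends as the C1 or C4 carbonyl oxygen). Ring A (C4a, C5–C8, C8a, oxygens on C5 and C8) is a 3,6-dioxygenated benzyne from 2,3-dibromohydroquinone bis-acetal, whose adjacent bromines come from bromine addition to p-benzoquinone and enolisation.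
4. The (S) carbinol centre is set on the small 3-furyl ketone (3-bromofuran plus the Weinreb amide of 4-methylpent-3-enoic acid, then Corey–Bakshi–Shibata reduction) before any naphthalene exists.
5. Ring order: ring A and the furan are bought; ring B is the only ring formed, in the aryne [4+2] step.

Key step: step 7

Remark: naphthoquinone numbering of the target is used throughout (side chain on C2, hydroxyls on C5 and C8, C1′ = carbinol carbon). The ranking O > ring carbon > CH2 > H holds at C1′ from furan 13 to target 24 and no step breaks a bond to C1′, so the (S) descriptor carries through unchanged. Compounds 1, 5, 8 and 22 are taken as commercial.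

**Route**

Step 1
Reactants: 1 p-benzoquinone (cyclohexa-2,5-diene-1,4-dione)
Product: 3 2,3-dibromobenzene-1,4-diol (2,3-dibromohydroquinone), via trans-dibromo enedione 2 (not isolated)
Conditions: Br2 (1.0 equiv), Et2O, 0 °C; then conc. H2SO4, 0 °C → rt
Reagents that add atoms: bromine, BrBr
Why: Electrophilic anti addition of bromine to one C=C of the quinone gives the trans-5,6-dibromo enedione 2, and acid-catalysed double enolisation (aromatising tautomerisation) should then give the hydroquinone with both bromines on adjacent ring carbons, without any organometallic intermediate.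

Step 2
Reactants: 3 2,3-dibromobenzene-1,4-diol
Product: 4 2,3-dibromo-1,4-bis(methoxymethoxy)benzene
Conditions: MOMCl, i-Pr2NEt, CH2Cl2, 0 °C → rt
Reagents that add atoms: chloromethyl methyl ether, COCCl
Why: Double O-alkylation of the acidic ortho-bromophenols with the α-chloro ether under amine base (acetal protection) should give ethers that withstand n-BuLi and are released later by mild acid.

Step 3
Reactants: 5 4-methylpent-3-enoic acid
Product: 7 N-methoxy-N,4-dimethylpent-3-enamide, via acyl imidazolide 6 (not isolated)
Conditions: 1,1′-carbonyldiimidazole, CH2Cl2, 0 °C → rt; then MeNH(OMe)·HCl, rt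
Reagents that add atoms: N,O-dimethylhydroxylamine hydrochloride, CNOC.Cl
Why: Weinreb amide formation through the acyl imidazolide under nearly neutral conditions avoids an acid chloride and should leave the β,γ-double bond in place.

Step 4
Reactants: 8 3-bromofuran; 7 N-methoxy-N,4-dimethylpent-3-enamide
Product: 11 1-(furan-3-yl)-4-methylpent-3-en-1-one, via furan-3-yllithium 9 (not isolated), via lithium hemiaminal alkoxide 10 (not isolated)
Conditions: n-BuLi, THF, −78 °C; then 7, −78 °C; AcOH quench at −78 °C
Reagents that add atoms: none
Why: Bromine–lithium exchange followed by Weinreb ketone synthesis: at −78 °C the furyllithium should not isomerise to the 2-lithio species, the chelated tetrahedral adduct 10 blocks over-addition, and the cold acetic acid quench should release the ketone without moving its β,γ-alkene into conjugation.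

Step 5
Reactants: 11 1-(furan-3-yl)-4-methylpent-3-en-1-one
Product: 13 (1S)-1-(furan-3-yl)-4-methylpent-3-en-1-ol, via alkoxy catecholborane 12 (not isolated)
Conditions: (R)-1-methyl-3,3-diphenyltetrahydro-1H,3H-pyrrolo[1,2-c][1,3,2]oxazaborole [(R)-Me-CBS, 10 mol %], catecholborane, PhMe, −78 °C; then MeOH, dilute aq. NaOH wash
Reagents that add atoms: none
Why: Corey–Bakshi–Shibata reduction: with the planar furyl ring as the large and the CH2 group as the small substituent, the (R)-oxazaborolidine–borane complex should deliver hydride to the Re face of the carbonyl (mirror image of the (S)-catalyst/aryl alkyl ketone → (R)-alcohol case), setting the (S) centre, while catecholborane at −78 °C does not hydroborate the trisubstituted alkene.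

Step 6
Reactants: 13 (1S)-1-(furan-3-yl)-4-methylpent-3-en-1-ol
Product: 14 tert-butyl{[(1S)-1-(furan-3-yl)-4-methylpent-3-en-1-yl]oxy}dimethylsilane
Conditions: TBSCl, imidazole, DMF, rt
Reagents that add atoms: tert-butyldimethylsilyl chloride, CC(C)(C)[Si](C)(C)Cl
Why: Standard O-silylation of a secondary alcohol gives an ether that is inert to n-BuLi and to the aryne and does not touch the stereocentre.

Step 7
Reactants: 4 2,3-dibromo-1,4-bis(methoxymethoxy)benzene; 14 tert-butyl{[(1S)-1-(furan-3-yl)-4-methylpent-3-en-1-yl]oxy}dimethylsilane
Product: 17 tert-butyl{[(1S)-1-[5,8-bis(methoxymethoxy)-1,4-dihydro-1,4-epoxynaphthalen-2-yl]-4-methylpent-3-en-1-yl]oxy}dimethylsilane (two bridgehead diastereomers), via aryllithium 15 (not isolated), via aryne 16 (not isolated)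
Conditions: 4 (1.5 equiv), n-BuLi (1.5 equiv, slow addition), PhMe/THF, −78 °C, then slow warming to rt
Reagents that add atoms: none
Why: Bromine–lithium exchange on 4 gives the ortho-bromoaryllithium 15, which loses LiBr on warming to 3,6-bis(methoxymethoxy)benzyne 16, and the furan of 14 adds through its C2 and C5 as the 4π partner in a concerted suprafacial [4+2] cycloaddition, the well-known fate of arynes generated from 1,2-dihaloarenes in the presence of furans. Ring B is closed intermolecularly as the six-membered carbocycle of a 7-oxabicyclo[2.2.1]heptadiene by forming C1–C8a and C4–C4a at the same time. The bridgehead carbons C1 and C4 become stereocentres without control (both furan faces react, giving two diastereomers relative to the fixed (S) centre), which is harmless because both are erased on aromatisation in step 8, and the (S) centre is not involved. Regiochemistry is no issue because 16 is symmetric about the midpoint of its strained bond, so only one constitution can form. The selectivity needed is capture of 16 by the furan diene and not by n-BuLi, by 15 or by an ene reaction of the trisubstituted alkene; it rests on exchange being complete at −78 °C before any aryne appears, on slow warming that keeps 16 dilute, and on the far higher aryne affinity of an electron-rich furan compared with an isolated alkene.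

Step 8
Reactants: 17 the 1,4-epoxy-1,4-dihydronaphthalene (diastereomer mixture)
Product: 18 2-[(1S)-1-(tert-butyldimethylsilyloxy)-4-methylpent-3-en-1-yl]-5,8-bis(methoxymethoxy)naphthalen-1-ol (expected major) and 19 3-[(1S)-1-(tert-butyldimethylsilyloxy)-4-methylpent-3-en-1-yl]-5,8-bis(methoxymethoxy)naphthalen-1-ol (regioisomers, carried on crude as the mixture)
Conditions: Cu(OTf)2 (5 mol %), 4 Å MS, CH2Cl2, 0 °C → rt, argon
Reagents that add atoms: none
Why: Lewis acid-catalysed isomerisation of a 7-oxabenzonorbornadiene to a 1-naphthol: a bridgehead C–O bond ionises to a benzylic, allylic cation stabilised by the ortho acetal oxygen, and a 1,2-hydride shift and enolisation follow, erasing both bridgehead stereocentres; cleavage of C4–O (allyl cation terminus on the substituted C2) is expected to dominate and give 18, either naphthol leads to the same quinone, and the catalytic anhydrous conditions should spare the acetals and the silyl ether.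

Step 9
Reactants: 18 and 19 (mixture from step 8)
Product: 20 2-[(1S)-1-(tert-butyldimethylsilyloxy)-4-methylpent-3-en-1-yl]-5,8-bis(methoxymethoxy)naphthalene-1,4-dione
Conditions: (KO3S)2NO, KH2PO4, acetone/H2O, 0 °C → rt
Reagents that add atoms: potassium nitrosodisulfonate, [K+].[K+].[O]N(S(=O)(=O)[O-])S(=O)(=O)[O-]
Why: Teuber oxidation: the nitroxyl radical abstracts the phenolic hydrogen, a second radical couples at the free para carbon (C4) and loss of HN(SO3K)2 gives the para-quinone, so 18 and 19 converge on one 2-substituted quinone, while ring A, which has no free hydroxyl, is not oxidised.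

Step 10
Reactants: 20 the protected quinone
Product: 21 alkannin, 5,8-dihydroxy-2-[(1S)-1-hydroxy-4-methylpent-3-en-1-yl]naphthalene-1,4-dione
Conditions: 3 M aq. HCl, THF, 0 °C → rt
Reagents that add atoms: none
Why: Acid hydrolysis removes the two aryl methoxymethyl acetals (assisted by hydrogen bonding of the emerging phenols to the peri carbonyls) and the secondary silyl ether in one operation; dilute aqueous acid without an alcohol cosolvent at or below room temperature should leave the trisubstituted alkene and the C1′ centre (only O–Si and O–CH2 bonds break) untouched.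

Step 11
Reactants: 21 alkannin; 22 3,3-dimethylacrylic acid (3-methylbut-2-enoic acid)
Product: 24 alkannin β,β-dimethylacrylate, (1S)-1-(5,8-dihydroxy-1,4-dioxo-1,4-dihydronaphthalen-2-yl)-4-methylpent-3-en-1-yl 3-methylbut-2-enoate, via O-acylisourea 23 (not isolated)
Conditions: DCC, 4-(dimethylamino)pyridine (cat.), CH2Cl2, 0 °C → rt
Reagents that add atoms: none
Why: Steglich esterification: the acid is activated as O-acylisourea 23 and passed on by the pyridine catalyst to the only nucleophilic hydroxyl, the secondary C1′–OH, because both phenols are held in strong hydrogen bonds to the quinone carbonyls; the C1′–O bond is not broken, so (S) is retained, and the near-neutral conditions should keep the acyl double bond in conjugation.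

**Compound list**

1 | p-benzoquinone (cyclohexa-2,5-diene-1,4-dione) | O=C1C=CC(=O)C=C1 | starting material
2 | trans-5,6-dibromocyclohex-2-ene-1,4-dione (racemic; one enantiomer drawn) | O=C1C=CC(=O)[C@H](Br)[C@H]1Br | intermediate (not isolated)
3 | 2,3-dibromobenzene-1,4-diol (2,3-dibromohydroquinone) | Oc1ccc(O)c(Br)c1Br | intermediate
4 | 2,3-dibromo-1,4-bis(methoxymethoxy)benzene | COCOc1ccc(OCOC)c(Br)c1Br | intermediate
5 | 4-methylpent-3-enoic acid | CC(C)=CCC(=O)O | starting material
6 | 1-(imidazol-1-yl)-4-methylpent-3-en-1-one | CC(C)=CCC(=O)n1ccnc1 | intermediate (not isolated)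
7 | N-methoxy-N,4-dimethylpent-3-enamide | CC(C)=CCC(=O)N(C)OC | intermediate
8 | 3-bromofuran | Brc1ccoc1 | starting material
9 | furan-3-yllithium | [Li]c1ccoc1 | intermediate (not isolated)
10 | lithium 1-(furan-3-yl)-1-[methoxy(methyl)amino]-4-methylpent-3-en-1-olate (racemic at the hemiaminal carbon) | CC(C)=CCC(O[Li])(N(C)OC)c1ccoc1 | intermediate (not isolated)
11 | 1-(furan-3-yl)-4-methylpent-3-en-1-one | CC(C)=CCC(=O)c1ccoc1 | intermediate
12 | 2-{[(1S)-1-(furan-3-yl)-4-methylpent-3-en-1-yl]oxy}-1,3,2-benzodioxaborole | CC(C)=CC[C@H](OB1Oc2ccccc2O1)c1ccoc1 | intermediate (not isolated)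
13 | (1S)-1-(furan-3-yl)-4-methylpent-3-en-1-ol | CC(C)=CC[C@H](O)c1ccoc1 | intermediate
14 | tert-butyl{[(1S)-1-(furan-3-yl)-4-methylpent-3-en-1-yl]oxy}dimethylsilane | CC(C)=CC[C@H](O[Si](C)(C)C(C)(C)C)c1ccoc1 | intermediate
15 | [2-bromo-3,6-bis(methoxymethoxy)phenyl]lithium | COCOc1ccc(OCOC)c(Br)c1[Li] | intermediate (not isolated)
16 | 3,6-bis(methoxymethoxy)benzyne (1,2-didehydro-3,6-bis(methoxymethoxy)benzene) | COCOC1=CC=C(OCOC)C#C1 | intermediate (not isolated)
17 | tert-butyl{[(1S)-1-[5,8-bis(methoxymethoxy)-1,4-dihydro-1,4-epoxynaphthalen-2-yl]-4-methylpent-3-en-1-yl]oxy}dimethylsilane, both bridgehead diastereomers | CC(C)=CC[C@H](O[Si](C)(C)C(C)(C)C)C1=CC2OC1c1c(OCOC)ccc(OCOC)c12 | intermediate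
18 | 2-[(1S)-1-(tert-butyldimethylsilyloxy)-4-methylpent-3-en-1-yl]-5,8-bis(methoxymethoxy)naphthalen-1-ol | CC(C)=CC[C@H](O[Si](C)(C)C(C)(C)C)c1ccc2c(OCOC)ccc(OCOC)c2c1O | intermediate
19 | 3-[(1S)-1-(tert-butyldimethylsilyloxy)-4-methylpent-3-en-1-yl]-5,8-bis(methoxymethoxy)naphthalen-1-ol | CC(C)=CC[C@H](O[Si](C)(C)C(C)(C)C)c1cc(O)c2c(OCOC)ccc(OCOC)c2c1 | intermediate
20 | 2-[(1S)-1-(tert-butyldimethylsilyloxy)-4-methylpent-3-en-1-yl]-5,8-bis(methoxymethoxy)naphthalene-1,4-dione | CC(C)=CC[C@H](O[Si](C)(C)C(C)(C)C)C1=CC(=O)c2c(OCOC)ccc(OCOC)c2C1=O | intermediate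
21 | alkannin, 5,8-dihydroxy-2-[(1S)-1-hydroxy-4-methylpent-3-en-1-yl]naphthalene-1,4-dione | CC(C)=CC[C@H](O)C1=CC(=O)c2c(O)ccc(O)c2C1=O | intermediate
22 | 3,3-dimethylacrylic acid (3-methylbut-2-enoic acid) | CC(C)=CC(=O)O | starting material
23 | O-(3-methylbut-2-enoyl)-N,N′-dicyclohexylisourea | CC(C)=CC(=O)OC(=NC1CCCCC1)NC1CCCCC1 | intermediate (not isolated)
24 | alkannin β,β-dimethylacrylate | CC(C)=CC[C@H](OC(=O)C=C(C)C)C1=CC(=O)c2c(O)ccc(O)c2C1=O | target

**Step count**

Total step count: 11. Longest linear sequence: 9 steps (steps 3–11, from 5 to 24); steps 1–2 form the aryne branch that joins at step 7.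

**Steps most likely to fail**

Step 7 (key step). What may go wrong: the aryne is intercepted by aryllithium 15 or by n-BuLi that has not yet exchanged, or n-BuLi metalates the furan at an α-position, so the limiting furan is not converted. The fallback sets out from 4 and comes back at 17; it releases the aryne with fluoride in the absence of any organolithium. n-BuLi is added at −78 °C to 4 in PhMe/THF that already holds B(O-i-Pr)3, so that aryllithium 15 is borylated as it forms and should give, after loss of LiO-i-Pr, diisopropyl [2-bromo-3,6-bis(methoxymethoxy)phenyl]boronate F1 (not isolated). Oxidation with H2O2/AcOH gives 2-bromo-3,6-bis(methoxymethoxy)phenol F2. HN(SiMe3)2 gives [2-bromo-3,6-bis(methoxymethoxy)phenoxy]trimethylsilane F3. n-BuLi (THF, −78 °C) then causes bromine–lithium exchange with immediate retro-Brook 1,3 O→C silyl shift to lithium 3,6-bis(methoxymethoxy)-2-(trimethylsilyl)phenoxide F4 (not isolated), which Tf2O converts into 3,6-bis(methoxymethoxy)-2-(trimethylsilyl)phenyl trifluoromethanesulfonate F5. CsF in MeCN at rt should then generate 16 from F5 slowly in the presence of 14 and give 17; the secondary silyl ether of 14 is expected to withstand these conditions.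

Step 10. What may go wrong: under aqueous acid the freed C1′ hydroxyl adds to the protonated prenyl alkene (tetrahydrofuran formation), the carbinol centre ionises with loss of configuration, or the silyl ether resists cleavage and forces harsher conditions. The fallback sets out from 20 and comes back at 24; it inverts the order so that the hydroxyl is acylated before any acid is used. HF·pyridine (THF/pyridine, 0 °C → rt) removes the silyl group to give 2-[(1S)-1-hydroxy-4-methylpent-3-en-1-yl]-5,8-bis(methoxymethoxy)naphthalene-1,4-dione F6. Steglich esterification with 22 (DCC, 4-(dimethylamino)pyridine, through 23) gives (1S)-1-[5,8-bis(methoxymethoxy)-1,4-dioxo-1,4-dihydronaphthalen-2-yl]-4-methylpent-3-en-1-yl 3-methylbut-2-enoate F7. Brief treatment with anhydrous CF3CO2H in CH2Cl2 at 0 °C, then aqueous NaHCO3, should remove the two peri acetals and deliver 24.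

Step 5. What may go wrong: poor enantiofacial discrimination, because the flat 3-furyl ring and the prenyl-bearing methylene differ little in size, and migration of the β,γ-double bond of 11 into conjugation before reduction. The fallback sets out from 8 and comes back at 13 (it also replaces steps 3 and 4); it makes the stereocentre by C–C bond formation on an aldehyde. Furan-3-yllithium 9 (from 8, n-BuLi, −78 °C) is formylated with DMF through lithium (dimethylamino)(furan-3-yl)methanolate F8 (not isolated) to furan-3-carbaldehyde F9. Keck allylation [allylSnBu3, (S)-BINOL, Ti(O-i-Pr)4 (cat.), 4 Å MS, CH2Cl2, −20 °C], expected to deliver allyl to the Si face, gives tributyl{[(1S)-1-(furan-3-yl)but-3-en-1-yl]oxy}stannane F10 (not isolated) and, after hydrolytic work-up, (1S)-1-(furan-3-yl)but-3-en-1-ol F11. Cross-metathesis with excess 2-methyl-2-butene and the second-generation Grubbs catalyst, (H2IMes)(PCy3)Cl2Ru=CHPh, converts the vinyl group into the prenyl group and should give 13.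

**Further compounds**

F1 | step 7 | diisopropyl [2-bromo-3,6-bis(methoxymethoxy)phenyl]boronate | COCOc1ccc(OCOC)c(Br)c1B(OC(C)C)OC(C)C
F2 | step 7 | 2-bromo-3,6-bis(methoxymethoxy)phenol | COCOc1ccc(OCOC)c(Br)c1O
F3 | step 7 | [2-bromo-3,6-bis(methoxymethoxy)phenoxy]trimethylsilane | COCOc1ccc(OCOC)c(Br)c1O[Si](C)(C)C
F4 | step 7 | lithium 3,6-bis(methoxymethoxy)-2-(trimethylsilyl)phenoxide | COCOc1ccc(OCOC)c([Si](C)(C)C)c1O[Li]
F5 | step 7 | 3,6-bis(methoxymethoxy)-2-(trimethylsilyl)phenyl trifluoromethanesulfonate | COCOc1ccc(OCOC)c([Si](C)(C)C)c1OS(=O)(=O)C(F)(F)F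
F6 | step 10 | 2-[(1S)-1-hydroxy-4-methylpent-3-en-1-yl]-5,8-bis(methoxymethoxy)naphthalene-1,4-dione | CC(C)=CC[C@H](O)C1=CC(=O)c2c(OCOC)ccc(OCOC)c2C1=O
F7 | step 10 | (1S)-1-[5,8-bis(methoxymethoxy)-1,4-dioxo-1,4-dihydronaphthalen-2-yl]-4-methylpent-3-en-1-yl 3-methylbut-2-enoate | CC(C)=CC[C@H](OC(=O)C=C(C)C)C1=CC(=O)c2c(OCOC)ccc(OCOC)c2C1=O
F8 | step 5 | lithium (dimethylamino)(furan-3-yl)methanolate | CN(C)C(O[Li])c1ccoc1
F9 | step 5 | furan-3-carbaldehyde | O=Cc1ccoc1
F10 | step 5 | tributyl{[(1S)-1-(furan-3-yl)but-3-en-1-yl]oxy}stannane | C=CC[C@H](O[Sn](CCCC)(CCCC)CCCC)c1ccoc1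
F11 | step 5 | (1S)-1-(furan-3-yl)but-3-en-1-ol | C=CC[C@H](O)c1ccoc1
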